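Ring A is made from a 2-pyrone instead of by coupling two hindered arenes. Ring A carries its ester carbon C1 between oxygens on C2 and C6, a methyl on C4 and hydrogens on C3 and C5. That pattern is a 3-carbomethoxy-4-aryloxy-6-methyl-2-pyrone in which the lactone C(=O)–O unit has been exchanged for a two-carbon ketene acetal. One thermal operation with 1,1-dimethoxyethene forms C1–C2 and C3–C4, expels CO2 and methanol, and leaves the arene with the diaryl ether already in place. The precursor is the pyrone bearing ring B through oxygen at C4, with the ring B benzylic alcohol masked as a tert-butyldiphenylsilyl ether.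

Key step: step 6

Remarks on the chemistry:
- 2-Hydroxy-3,5-dimethoxybenzaldehyde is assumed to be a catalogue compound.
- The benzylic oxygen is carried as a tert-butyldiphenylsilyl ether because BCl3 can convert benzylic alcohols and labile benzylic silyl ethers into benzylic chlorides. A silyl group expected to outlast BCl3 is therefore used and removed with fluoride in the last step.
- The only chiral compound is the transient cycloadduct 12, which is racemic.

Step 1
Reactants: 1 dimethyl malonate; 2 2,2,6-trimethyl-4H-1,3-dioxin-4-one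
Product: 5 methyl 4-hydroxy-6-methyl-2-oxo-2H-pyran-3-carboxylate, via acetylketene 3 (not isolated), via dimethyl acetoacetylmalonate 4 (not isolated)
Conditions: NaH, THF, 0 °C; then 2 (slow addition), PhMe, 110 °C; 1 M HCl
Reagents that add atoms: none
Why: Thermal retro-[4+2] of dioxinone 2 releases acetylketene 3, which C-acylates sodium dimethyl malonate, and tricarbonyl 4 lactonises through its enol oxygen with loss of methanol (acylketene acetoacetylation then 4-hydroxy-2-pyrone cyclisation, as known for diketene with malonate enolates).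

Step 2
Reactants: 5 methyl 4-hydroxy-6-methyl-2-oxo-2H-pyran-3-carboxylate
Product: 6 methyl 6-methyl-4-[(4-methylphenyl)sulfonyloxy]-2-oxo-2H-pyran-3-carboxylate
Conditions: TsCl, Et3N, CH2Cl2, 0 °C to rt
Reagents that add atoms: p-toluenesulfonyl chloride, Cc1ccc(cc1)S(Cl)(=O)=O
Why: The acidic C4 hydroxyl (a vinylogous carboxylic acid) is O-sulfonylated under amine base, the standard tosylation of 4-hydroxy-2-pyrones, which turns C4 into a vinylogous mixed anhydride.

Step 3
Reactants: 7 2-hydroxy-3,5-dimethoxybenzaldehyde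
Product: 8 2-(hydroxymethyl)-4,6-dimethoxyphenol
Conditions: NaBH4, MeOH, 0 °C; aq. NH4Cl
Reagents that add atoms: none
Why: Borohydride reduction of the aryl aldehyde to the benzylic alcohol, with no other reducible group present.

Step 4
Reactants: 8 2-(hydroxymethyl)-4,6-dimethoxyphenol
Product: 9 2-[(tert-butyldiphenylsilyloxy)methyl]-4,6-dimethoxyphenol
Conditions: TBDPSCl (1.05 equiv), imidazole, DMF, 0 °C
Reagents that add atoms: tert-butyl(chloro)diphenylsilane, CC(C)(C)[Si](Cl)(c1ccccc1)c1ccccc1
Why: Selective silyl ether formation, since the unhindered primary alcohol should react with the bulky chlorosilane much faster than the phenol, which is flanked by a methoxy group and the CH2 substituent.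

Step 5
Reactants: 6 methyl 6-methyl-4-[(4-methylphenyl)sulfonyloxy]-2-oxo-2H-pyran-3-carboxylate; 9 2-[(tert-butyldiphenylsilyloxy)methyl]-4,6-dimethoxyphenol
Product: 10 methyl 4-[2-[(tert-butyldiphenylsilyloxy)methyl]-4,6-dimethoxyphenoxy]-6-methyl-2-oxo-2H-pyran-3-carboxylate
Conditions: K2CO3, DMF, 0 °C to rt
Reagents that add atoms: none
Why: Addition–elimination (vinylic nucleophilic substitution) of the phenoxide at C4, the β-carbon of both the lactone carbonyl and the C3 ester, with tosylate as leaving group, so the hindered diaryl-ether oxygen is attached as a vinylogous carbonate without any aryl–oxygen coupling.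

Step 6
Reactants: 10 methyl 4-[2-[(tert-butyldiphenylsilyloxy)methyl]-4,6-dimethoxyphenoxy]-6-methyl-2-oxo-2H-pyran-3-carboxylate; 11 1,1-dimethoxyethene
Product: 14 methyl 2-[2-[(tert-butyldiphenylsilyloxy)methyl]-4,6-dimethoxyphenoxy]-6-methoxy-4-methylbenzoate, via bicyclic lactone 12 (not isolated), via dimethoxycyclohexadiene 13 (not isolated)
Conditions: 11 (6 equiv), PhMe, 130 °C, sealed tube
Reagents that add atoms: none
Why: The electron-poor pyrone diene (C3 to C6, lowered by the C3 ester and the lactone carbonyl) and the electron-rich ketene acetal 11 combine in an inverse-electron-demand [4+2] cycloaddition, probably asynchronous with the CH2–C6 bond leading, to give the 2-oxabicyclo[2.2.2]octenone 12; retro-[4+2] loss of CO2 gives diene 13, and 1,2-elimination of methanol aromatises it to 14. The closest known reaction is the thermal conversion of 3-carbomethoxy-2-pyrones with 1,1-dimethoxyethene into methyl 2-methoxybenzoates. Ring A is closed as a six-membered carbocycle by intermolecular [4+2] cycloaddition across the diene termini followed by cycloreversion, so no exo/endo ring-closure rule applies. No stereocentre survives, because the two bridgehead centres of racemic 12 are erased on CO2 loss and aromatisation. The step needs regioselectivity (ketene acetal CH2 to pyrone C6, acetal carbon to the ester-bearing C3), which the polarisation of the dienyl ester secures: C6 is the electrophilic terminus and C3 best carries the developing negative charge. It also needs chemoselectivity against ipso displacement of the aryloxide at C4, which the neutral, non-polar, Lewis-acid-free conditions and the shielding of C4 by the 2,6-disubstituted aryloxy group should favour.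

Step 7
Reactants: 14 methyl 2-[2-[(tert-butyldiphenylsilyloxy)methyl]-4,6-dimethoxyphenoxy]-6-methoxy-4-methylbenzoate
Product: 15 methyl 2-[2-[(tert-butyldiphenylsilyloxy)methyl]-4,6-dimethoxyphenoxy]-6-hydroxy-4-methylbenzoate
Conditions: BCl3 (1.5 equiv), CH2Cl2, −78 to 0 °C; aq. NaHCO3
Reagents that add atoms: none
Why: Chelation-directed demethylation, in which BCl3 bridges the ring A ester carbonyl and the ortho methoxy oxygen and chloride removes only that methyl, while the ring B methoxy groups have no neighbouring carbonyl and the bulky, weakly basic silyl ether should survive at low temperature.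

Step 8
Reactants: 15 methyl 2-[2-[(tert-butyldiphenylsilyloxy)methyl]-4,6-dimethoxyphenoxy]-6-hydroxy-4-methylbenzoate; 16 prenyl bromide (1-bromo-3-methylbut-2-ene)
Product: 17 methyl 2-[2-[(tert-butyldiphenylsilyloxy)methyl]-4,6-dimethoxyphenoxy]-4-methyl-6-(3-methylbut-2-enyloxy)benzoate
Conditions: K2CO3, DMF, rt
Reagents that add atoms: none
Why: Williamson O-alkylation of the salicylate phenoxide with the allylic bromide, with the only other hydroxyl silylated so that no selectivity question arises.

Step 9
Reactants: 17 methyl 2-[2-[(tert-butyldiphenylsilyloxy)methyl]-4,6-dimethoxyphenoxy]-4-methyl-6-(3-methylbut-2-enyloxy)benzoate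
Product: 18 methyl 2-[2-(hydroxymethyl)-4,6-dimethoxyphenoxy]-4-methyl-6-(3-methylbut-2-enyloxy)benzoate
Conditions: Bu4NF, AcOH (1:1), THF, rt
Reagents that add atoms: none
Why: Fluoride-driven silyl ether cleavage, buffered with acetic acid so that no free alkoxide can attack the ring A ester, with the ester, prenyl ether and diaryl ether inert.

Compound list
1 | dimethyl malonate | COC(=O)CC(=O)OC | starting material
2 | 2,2,6-trimethyl-4H-1,3-dioxin-4-one | CC1=CC(=O)OC(C)(C)O1 | starting material
3 | acetylketene (buta-1-ene-1,3-dione), not isolated | CC(=O)C=C=O | intermediate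
4 | dimethyl 2-(3-oxobutanoyl)propanedioate (dimethyl acetoacetylmalonate), formed as its sodium enolate, not isolated | COC(=O)C(C(=O)OC)C(=O)CC(C)=O | intermediate
5 | methyl 4-hydroxy-6-methyl-2-oxo-2H-pyran-3-carboxylate | COC(=O)C1=C(O)C=C(C)OC1=O | intermediate
6 | methyl 6-methyl-4-[(4-methylphenyl)sulfonyloxy]-2-oxo-2H-pyran-3-carboxylate | COC(=O)C1=C(OS(=O)(=O)c2ccc(C)cc2)C=C(C)OC1=O | intermediate
7 | 2-hydroxy-3,5-dimethoxybenzaldehyde | COc1cc(C=O)c(O)c(OC)c1 | starting material
8 | 2-(hydroxymethyl)-4,6-dimethoxyphenol | COc1cc(CO)c(O)c(OC)c1 | intermediate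
9 | 2-[(tert-butyldiphenylsilyloxy)methyl]-4,6-dimethoxyphenol | COc1cc(CO[Si](c2ccccc2)(c2ccccc2)C(C)(C)C)c(O)c(OC)c1 | intermediate
10 | methyl 4-[2-[(tert-butyldiphenylsilyloxy)methyl]-4,6-dimethoxyphenoxy]-6-methyl-2-oxo-2H-pyran-3-carboxylate | COC(=O)C1=C(Oc2c(CO[Si](c3ccccc3)(c3ccccc3)C(C)(C)C)cc(OC)cc2OC)C=C(C)OC1=O | intermediate
11 | 1,1-dimethoxyethene | C=C(OC)OC | starting material
12 | methyl 5-[2-[(tert-butyldiphenylsilyloxy)methyl]-4,6-dimethoxyphenoxy]-8,8-dimethoxy-1-methyl-3-oxo-2-oxabicyclo[2.2.2]oct-5-ene-4-carboxylate, racemic, bridgehead configuration fixed by the bicycle, not isolated | COC(=O)C12C(=O)OC(C)(C=C1Oc3c(CO[Si](c4ccccc4)(c5ccccc5)C(C)(C)C)cc(OC)cc3OC)CC2(OC)OC | intermediate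
13 | methyl 2-[2-[(tert-butyldiphenylsilyloxy)methyl]-4,6-dimethoxyphenoxy]-6,6-dimethoxy-4-methylcyclohexa-1,3-diene-1-carboxylate, not isolated | COC(=O)C1=C(Oc2c(CO[Si](c3ccccc3)(c4ccccc4)C(C)(C)C)cc(OC)cc2OC)C=C(C)CC1(OC)OC | intermediate
14 | methyl 2-[2-[(tert-butyldiphenylsilyloxy)methyl]-4,6-dimethoxyphenoxy]-6-methoxy-4-methylbenzoate | COC(=O)c1c(OC)cc(C)cc1Oc1c(CO[Si](c2ccccc2)(c2ccccc2)C(C)(C)C)cc(OC)cc1OC | intermediate
15 | methyl 2-[2-[(tert-butyldiphenylsilyloxy)methyl]-4,6-dimethoxyphenoxy]-6-hydroxy-4-methylbenzoate | COC(=O)c1c(O)cc(C)cc1Oc1c(CO[Si](c2ccccc2)(c2ccccc2)C(C)(C)C)cc(OC)cc1OC | intermediate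
16 | prenyl bromide (1-bromo-3-methylbut-2-ene) | CC(C)=CCBr | starting material
17 | methyl 2-[2-[(tert-butyldiphenylsilyloxy)methyl]-4,6-dimethoxyphenoxy]-4-methyl-6-(3-methylbut-2-enyloxy)benzoate | COC(=O)c1c(OCC=C(C)C)cc(C)cc1Oc1c(CO[Si](c2ccccc2)(c2ccccc2)C(C)(C)C)cc(OC)cc1OC | intermediate
18 | methyl 2-[2-(hydroxymethyl)-4,6-dimethoxyphenoxy]-4-methyl-6-(3-methylbut-2-enyloxy)benzoate (achiral) | COC(=O)c1c(OCC=C(C)C)cc(C)cc1Oc1c(CO)cc(OC)cc1OC | target

Total step count: 9. Longest linear sequence: 7 steps (7 → 8 → 9 → 10 → 14 → 15 → 17 → 18, or equally 1 → 5 → 6 → 10 → 14 → 15 → 17 → 18).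

Steps most likely to fail

1. Step 6. The C4 aryloxy donor raises the diene LUMO, so cycloaddition may be slow enough for the ketene acetal to oligomerise first. Alternatively the ketene acetal may attack C4 and expel the phenoxide instead of adding across C3/C6. The fallback gives up the pyrone for a preformed ring A and makes the diaryl ether by palladium-catalysed C–O cross-coupling. It sets out from phenol 9 and comes back at 14. Purchased methyl 2,6-dihydroxy-4-methylbenzoate F1 is mono-methylated (MeI, 1 equiv, K2CO3, acetone) to methyl 2-hydroxy-6-methoxy-4-methylbenzoate F2. Triflation (Tf2O, pyridine, CH2Cl2) gives methyl 2-methoxy-4-methyl-6-(trifluoromethylsulfonyloxy)benzoate F3. F3 is coupled with 9 using Pd(OAc)2, 2-di-tert-butylphosphino-2',4',6'-triisopropylbiphenyl and K3PO4 in toluene at 100 °C to give 14.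

2. Step 5. The hindered phenoxide may attack sulfur of the tosylate (sulfonyl transfer, returning the pyrone oxide) or open the lactone, instead of substituting at C4. The fallback uses an electrophile with no second electrophilic centre on the leaving group. It sets out from 5 and comes back at 10. POCl3 with Et3N converts 5 into the vinylogous acid chloride methyl 4-chloro-6-methyl-2-oxo-2H-pyran-3-carboxylate F4, which is treated with 9 and K2CO3 in MeCN to give 10.

3. Step 7. The Lewis acid may strip the silyl group and ionise the benzylic C–O bond, leading to chloride substitution at the benzylic carbon. If the demethylation needs warming, a ring B methoxy group may also be lost. The fallback takes the benzylic carbon through the Lewis-acid step as an aldehyde, which BCl3 tolerates. It sets out from 14 and comes back at 18.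
   - Bu4NF in THF gives methyl 2-[2-(hydroxymethyl)-4,6-dimethoxyphenoxy]-6-methoxy-4-methylbenzoate F5.
   - MnO2 in CH2Cl2 gives methyl 2-(2-formyl-4,6-dimethoxyphenoxy)-6-methoxy-4-methylbenzoate F6.
   - BCl3 at −78 to 0 °C gives methyl 2-(2-formyl-4,6-dimethoxyphenoxy)-6-hydroxy-4-methylbenzoate F7.
   - Prenyl bromide 16 with K2CO3 in DMF gives methyl 2-(2-formyl-4,6-dimethoxyphenoxy)-4-methyl-6-(3-methylbut-2-enyloxy)benzoate F8.
   - NaBH4 in MeOH at 0 °C reduces only the aldehyde and gives 18.

Further compounds
F1 | step 6 | methyl 2,6-dihydroxy-4-methylbenzoate (purchased) | COC(=O)c1c(O)cc(C)cc1O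
F2 | step 6 | methyl 2-hydroxy-6-methoxy-4-methylbenzoate | COC(=O)c1c(O)cc(C)cc1OC
F3 | step 6 | methyl 2-methoxy-4-methyl-6-(trifluoromethylsulfonyloxy)benzoate | COC(=O)c1c(OC)cc(C)cc1OS(=O)(=O)C(F)(F)F
F4 | step 5 | methyl 4-chloro-6-methyl-2-oxo-2H-pyran-3-carboxylate | COC(=O)C1=C(Cl)C=C(C)OC1=O
F5 | step 7 | methyl 2-[2-(hydroxymethyl)-4,6-dimethoxyphenoxy]-6-methoxy-4-methylbenzoate | COC(=O)c1c(OC)cc(C)cc1Oc1c(CO)cc(OC)cc1OC
F6 | step 7 | methyl 2-(2-formyl-4,6-dimethoxyphenoxy)-6-methoxy-4-methylbenzoate | COC(=O)c1c(OC)cc(C)cc1Oc1c(C=O)cc(OC)cc1OC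
F7 | step 7 | methyl 2-(2-formyl-4,6-dimethoxyphenoxy)-6-hydroxy-4-methylbenzoate | COC(=O)c1c(O)cc(C)cc1Oc1c(C=O)cc(OC)cc1OC
F8 | step 7 | methyl 2-(2-formyl-4,6-dimethoxyphenoxy)-4-methyl-6-(3-methylbut-2-enyloxy)benzoate | COC(=O)c1c(OCC=C(C)C)cc(C)cc1Oc1c(C=O)cc(OC)cc1OC
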